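The data were computed from invented constants; the scatter is artificial.

You have no constants for these steps yet, so you reckon from the charges and take the speeds from the runs.

in all of them: J 0.475 M

| run | L | remark | time |
|---|---|---|---|
| alpha | 0.50 M (in portions, 4) | the very flask that is asked about, followed so far; portions every 2.0 min |  |
| delta | 0.25 M (in portions, 4) | run made earlier; portions every 2.0 min |  |
| flask | 0.50 M (in portions, 4) | the portions of L follow each other after 2.0 min, the first at the start | 30 min |

| run | time / min | X / % | L / % |
|---|---|---|---|
| alpha | 1.00 | 25.4 | 3.0 |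
| alpha | 1.33 | 26.1 | 0.6 |
| alpha | 2.00 | 25.0 | 0 |
| alpha | 3.00 | 51.4 | 0 |
| alpha | 5.00 | 74.8 | 0.1 |
| alpha | 8.00 | 92.9 | 5.5 |
| alpha | 12.0 | 94.9 | 5.8 |
| delta | 2.50 | 50.3 | 0 |
| delta | 4.00 | 47.1 | 1.8 |
| delta | 6.00 | 74.3 | 0 |
| delta | 8.00 | 99.3 | 0 |
| delta | 12.0 | 100.9 | 0.2 |
| delta | 20.0 | 100.9 | 0.4 |
| delta | 30.0 | 100.9 | 1.4 |

(readings scatter by 1 percentage point)

- for D the Q are counted in
- as a solid, counted per litre of solution: Q
- steps under discussion: L + J -> X + D; Q <-> D; L + D -> E

- X present at 30 min, in percent of the L charged
- L present at 30 min, in percent of the L charged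

In the first instants a portion puts 0.125 M of L against 0.475 M of J, more J than L. In the alpha run L reads 3.0% after 1.00 min and 0.6% after 1.33 min, so L + J finishes a portion well inside the 2.0 min between additions. The delta run, with J above L, reads X at 100.9% after 12.0 min, so you count one X per L. The alpha run reads X at 94.9% after 12.0 min, close to J charged over L charged, 95.0%, so you count one J per X.

The middle is plain subtraction. Before the last portion, J stands at 0.100 M, less than the portion, so J is the limiting reagent of this flask. X can reach 95.0% of the charge, and the rest is the spare L, one minus J charged over L charged, 5.00%.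

At the end, the alpha readings at 12.0 min are X 94.9% and L 5.8%, summing to 100.7%, so within the scatter no loss shows yet. What can still move the spare L is L + D, which takes no X. My reckoning for this flask is X at 95.0% and L a little under 5.00%.

The forecast says X 95% and L 4.5%: “So L + D is slow at most”. The flask gives X 95.0% and L 4.53%.

    L + J → X + D (k = 0.610 L mol⁻¹ s⁻¹)
    Q ⇌ D, rate k2*(cs2 - [D]) while solid is left; crystals form when [D] > cs2 (solubility = 14.0 mM, k = 1.00 s⁻¹)
    L + D → E (k = 0.00410 L mol⁻¹ s⁻¹)

In this flask at 2.36 min, the half-life of L is 0.083 min by L + J and 190 min by L + D, the latter long against the 30 min asked about. At 30.0 min, the spare 5.00% of this flask is shared between L at 4.53% and E at 0.471%. For the neighbour charged with 1.2 M of L, the same rule gives a ceiling of 39.6% and a spare of 60.4%, and that flask holds X 39.6%, L 55.3% and E 5.10%.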